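(The earlier runs and the new flask are simulated for substances that don't exist; the scatter is artificial.)

Friday's and Wednesday's runs show target turning into over-reaction product at a rate that can be read directly. The share asked for, a selectivity, is reckoned here from that rate.

| flask | substrate | coupling partner | remark | time |
|---|---|---|---|---|
| Tuesday's | 20 mM | 24 mM | run made earlier |  |
| Saturday's | 20 mM | 12 mM | run made earlier |  |
| Friday's | 20 mM | 18 mM | run made earlier |  |
| Wednesday's | 40 mM | 24 mM | run made earlier |  |
| north-east | 20 mM (fed, over 80 s) | 24.0 mM | all else is in the flask from the start; the feed brings no volume worth counting | 3.0 min |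
| north-west | 20 mM | 24.0 mM (fed, over 80 s) | all else is in the flask from the start; the feed brings no volume worth counting | 3.0 min |
| south-west | 20 mM | 24.0 mM | everything together at the start | 3.0 min |

Tuesday's run (percent of the substrate charged)

| time / s | target / % | over-reaction product / % |
|---|---|---|
| 10.0 | 0 | 0.8 |
| 15.0 | 0.8 | 0 |
| 30.0 | 1.4 | 0 |
| 60.0 | 2.6 | 0.9 |
| 120 | 4.8 | 3.5 |

Saturday's run (percent of the substrate charged)

| time / min | target / % | over-reaction product / % |
|---|---|---|
| 0.250 | 0 | 0.8 |
| 0.833 | 1.4 | 0.1 |
| 1.33 | 2.4 | 2.0 |
| 2.00 | 4.8 | 2.1 |
| 3.00 | 4.4 | 3.8 |

Friday's run (percent of the substrate charged)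

| time / min | target / % | over-reaction product / % |
|---|---|---|
| 0.667 | 1.1 | 0 |
| 1.33 | 4.8 | 1.4 |
| 2.00 | 4.6 | 2.5 |
| 2.50 | 5.5 | 4.8 |
| 3.00 | 6.3 | 6.3 |

Wednesday's run (percent of the substrate charged)

| time / min | target / % | over-reaction product / % |
|---|---|---|
| 0.667 | 1.1 | 0.3 |
| 1.33 | 2.7 | 1.1 |
| 2.00 | 4.7 | 3.5 |
| 2.50 | 5.8 | 5.6 |
| 3.00 | 6.0 | 6.1 |

(standard deviation of a reading: 0.5 percentage points)

* the best flask by share of target in target plus over-reaction product; "all alike" if 1.5 percentage points covers them all (north-east / north-west / south-west / all alike)
* share of target in target plus over-reaction product at the end, north-east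
* share of target in target plus over-reaction product at the end, north-west
* share of target in target plus over-reaction product at the end, south-west

- the analysis behind the earlier runs scatters by 0.5 percentage points, standard deviation
- steps thought possible: coupling partner + intermediate B <-> target; target -> over-reaction product; substrate <-> intermediate B; substrate + coupling partner <-> intermediate A

From 2.00 min to 3.00 min, over-reaction product rose by 3.8 percentage points of the charge on Friday and by 2.6 points on Wednesday, while target averaged 5.45% and 5.35%. Pooling the two gives the chance per minute that one molecule of target is lost, the loss constant 0.593 /min. It is a reading with scatter: Friday's pair gives 0.697 /min, Wednesday's 0.486 /min.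

A target molecule of age a survives with chance exp(−ka). If molecules are born evenly over a window T, the surviving fraction is the average of that chance: (one minus exp(−kT)) divided by kT. Tuesday's run did not enter k, so it can test this. At 120 s the formula gives 58.6%, and the readings give 57.8%.

My reckoning for south-west uses the whole 3.0 min as window, which gives 46.7%. For north-west, Saturday's run, with 50.0% of Tuesday's partner, had 6.90% in target plus over-reaction product at 2.00 min, against Tuesday's 8.30%. The north-west feed supplies that fraction within 40.0 s, so I keep the window and the same 46.7%. In north-east the average substrate molecule enters 40.0 s late, which shortens the window to 2.33 min and gives 54.2%.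

The forecast, higher than this reckoning, gave 58%, 52% and 51% for north-east, north-west and south-west, with north-east best: “feeding substrate makes the target younger on average”.

The flasks give 54.5%, 46.1% and 46.7% in that order, and the best is north-east.

    coupling partner + intermediate B ⇌ target (K = 18.0 /M, k = 0.470 /M/s)
    target → over-reaction product (k = 0.0110 /s)
    substrate ⇌ intermediate B (K = 3.70, k = 0.0130 /s)
    substrate + coupling partner ⇌ intermediate A (K = 97.0 /M, k = 11.0 /M/s)

North-west lies 0.60 points under the reckoned share and north-east 0.30 points above its own. The neighbouring flask is north-west read later, at 5.0 min. With that whole time as window, 0.593 /min gives 32.0%. The flask gives 27.9%, which is 4.1 points lower, with target at 7.23% and over-reaction product at 18.7% of the charge.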